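**Retrosynthetic overview**
1. Last bond C1–CH2: samarium Barbier coupling of the tricyclic iodide 24 with the ring-A ketone 10; the tertiary carbinol C1 is set in this step.
2. The bromo-dimethylcyclohexane ring is not made as a six-membered ring. Cyclopentenone 1 is β-borylated asymmetrically (C–B next to CMe2) and converted to the 1-siloxybicyclo[3.1.0]hexane 4. β-Scission of its zero-bridge bond C1–C5 inserts the cyclopropane CH2 and enlarges the five-membered ring to cyclohexanone 6. C–B is then turned into C–Br with inversion.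
3. What makes the key step possible: the enol-silane double bond lies between the carbonyl carbon and the CH2 next to the boron-bearing carbon. The cyclopropanol bond that breaks is therefore the one that puts the new CH2 between C=O and that CH2.
4. Tricycle 24: an intramolecular Diels–Alder reaction of triene 21 ((Z)-β-bromoacrylate plus 2-methyl-diene) forms the cyclopentane and the cyclohexene together, with three stereocentres relayed from one organocatalytically set centre. Acid lactonisation closes the third ring.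
5. Ring order: five-membered carbocycle (bought) → ring A by expansion; separately hydrindene (two rings at once) → lactone; then union.

Key step: step 4

Remark: Bpin = 4,4,5,5-tetramethyl-1,3,2-dioxaborolan-2-yl. Both enantiomers of the chiral ligand, the prolinol catalyst and the oxazolidinone are assumed available; the one giving the drawn configuration is used.

**Route**

Step 1
Reactants: 1 4,4-dimethylcyclopent-2-en-1-one
Product: 2 (R)-4,4-dimethyl-3-(Bpin)cyclopentan-1-one
Conditions: B2pin2 (1.1 equiv), CuCl (3 mol%), NaOtBu (6 mol%), Josiphos-type bisphosphine (4 mol%), MeOH (2 equiv), THF, rt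
Reagents that add atoms: bis(pinacolato)diboron, CC1(C)OB(OC1(C)C)B2OC(C)(C)C(C)(C)O2
Why: Copper-catalysed asymmetric conjugate borylation of a cyclic enone should place boron on C3 next to the quaternary carbon, the chiral Cu–Bpin complex choosing the enone face and so setting the (R) stereocentre that becomes C4 of ring A.

Step 2
Reactants: 2 (R)-4,4-dimethyl-3-(Bpin)cyclopentan-1-one
Product: 3 trimethyl{[(3R)-4,4-dimethyl-3-(Bpin)cyclopent-1-en-1-yl]oxy}silane
Conditions: LDA (1.05 equiv), THF, −78 °C; then TMSCl, −78 → 0 °C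
Reagents that add atoms: chlorotrimethylsilane, C[Si](C)(C)Cl
Why: Kinetic enolisation with LDA should occur at C2 (the α-CH2 at C5 is neopentyl and hindered by the gem-dimethyl group) and O-silylation then gives the Δ1,2 silyl enol ether; C3 is untouched.

Step 3
Reactants: 3 trimethyl{[(3R)-4,4-dimethyl-3-(Bpin)cyclopent-1-en-1-yl]oxy}silane
Product: 4 (4R)-3,3-dimethyl-4-(Bpin)-1-(trimethylsilyloxy)bicyclo[3.1.0]hexane (cyclopropane CH2 anti to Bpin)
Conditions: Et2Zn, CH2I2, CH2Cl2, 0 °C → rt
Reagents that add atoms: diiodomethane, ICI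
Why: Furukawa-modified Simmons–Smith cyclopropanation of the electron-rich silyl enol ether should add CH2 anti to the Bpin group; either cyclopropane diastereomer would serve, since both new centres are lost in step 4.

Step 4
Reactants: 4 (4R)-3,3-dimethyl-4-(Bpin)-1-(trimethylsilyloxy)bicyclo[3.1.0]hexane
Product: 6 (R)-3,3-dimethyl-4-(Bpin)cyclohexan-1-one, via cyclopropanol 5 (not isolated)
Conditions: K2CO3 (cat.), MeOH, 0 °C; then Mn(pic)3 (2.2 equiv), Bu3SnH (3 equiv), DMF, 0 °C
Reagents that add atoms: none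
Why: Methanolysis frees cyclopropanol 5, Mn(III) oxidises it to the alkoxy radical, and β-scission of the zero-bridge bond C1–C5 inserts the cyclopropane CH2 (C6) between C1 and C5, so the cyclopentane becomes the cyclohexanone; the secondary C5 radical is then reduced by Bu3SnH. The closest known reaction type is the Saegusa–Ito/Narasaka oxidative ring expansion of 1-oxybicyclo[n.1.0]alkanes. No ring is closed by cyclisation: ring A arises purely by enlargement of the five-membered ring (5 → 6). No new stereocentre is formed, and the boron-bearing carbon (C4 of 6) is never a radical centre, so it keeps the configuration from step 1. The step needs internal (C1–C5) rather than external (C1–C6) scission, which the secondary ring radical and the release of bicyclic strain should secure. It also needs H-transfer to be faster than a 1,2-boryl shift of the β-boryl radical, which the excess of Bu3SnH should secure.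

Step 5
Reactants: 6 (R)-3,3-dimethyl-4-(Bpin)cyclohexan-1-one
Product: 7 (8R)-7,7-dimethyl-8-(Bpin)-1,4-dioxaspiro[4.5]decane
Conditions: (TMSOCH2)2 (1.5 equiv), TMSOTf (5 mol%), CH2Cl2, −78 °C
Reagents that add atoms: 1,2-bis(trimethylsilyloxy)ethane, C[Si](C)(C)OCCO[Si](C)(C)C
Why: Noyori ketalisation under aprotic conditions should protect the ketone against the aryllithium of step 6 without exchanging the pinacol ester.

Step 6
Reactants: 7 (8R)-7,7-dimethyl-8-(Bpin)-1,4-dioxaspiro[4.5]decane
Product: 9 (8S)-8-bromo-7,7-dimethyl-1,4-dioxaspiro[4.5]decane, via aryl boronate complex 8 (not isolated)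
Conditions: 1-bromo-3,5-bis(trifluoromethyl)benzene, n-BuLi, THF, −78 °C; add 7; then NBS, −78 °C → rt
Reagents that add atoms: N-bromosuccinimide, O=C1CCC(=O)N1Br
Why: Stereospecific electrophilic bromination of a secondary boronic ester through its aryl boronate complex (SE2 with inversion) should convert (R)-C–B into (S)-C–Br, avoiding any nucleophilic substitution at the neopentyl carbon.

Step 7
Reactants: 9 (8S)-8-bromo-7,7-dimethyl-1,4-dioxaspiro[4.5]decane
Product: 10 (S)-4-bromo-3,3-dimethylcyclohexan-1-one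
Conditions: 1 M aq. HCl, THF, rt
Reagents that add atoms: water, O
Why: Acid-catalysed ketal hydrolysis; the hindered secondary bromide should be inert to dilute aqueous acid.

Step 8
Reactants: 11 tert-butyl 2-(diethoxyphosphoryl)acetate; 12 2-(3-bromopropyl)-1,3-dioxolane
Product: 13 tert-butyl 2-(diethoxyphosphoryl)-5-(1,3-dioxolan-2-yl)pentanoate (racemic)
Conditions: NaH, DMF, 0 → 50 °C
Reagents that add atoms: none
Why: SN2 C-alkylation of the sodium phosphonoacetate anion by a primary bromide.

Step 9
Reactants: 13 tert-butyl 2-(diethoxyphosphoryl)-5-(1,3-dioxolan-2-yl)pentanoate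
Product: 14 (E)-3-(tert-butoxycarbonyl)-6-(1,3-dioxolan-2-yl)hex-2-enoic acid
Conditions: glyoxylic acid monohydrate, LiCl, DBU (2.2 equiv), MeCN, 0 °C → rt; acidic work-up
Reagents that add atoms: glyoxylic acid, O=CC(=O)O
Why: Horner–Wadsworth–Emmons olefination (Masamune–Roush conditions) should give the trisubstituted alkene with CO2H trans to the tert-butyl ester.

Step 10
Reactants: 14 (E)-3-(tert-butoxycarbonyl)-6-(1,3-dioxolan-2-yl)hex-2-enoic acid
Product: 15 (2S*,3R*)-2,3-dibromo-3-(tert-butoxycarbonyl)-6-(1,3-dioxolan-2-yl)hexanoic acid (racemic)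
Conditions: Br2, CHCl3, rt → 40 °C, dark
Reagents that add atoms: bromine, BrBr
Why: Anti addition of bromine to the (E)-alkene gives one racemic dibromide, which fixes the geometry of the next step.

Step 11
Reactants: 15 (2S*,3R*)-2,3-dibromo-3-(tert-butoxycarbonyl)-6-(1,3-dioxolan-2-yl)hexanoic acid
Product: 16 tert-butyl (Z)-2-(bromomethylidene)-5-(1,3-dioxolan-2-yl)pentanoate
Conditions: Et3N (2.2 equiv), DMF, rt
Reagents that add atoms: none
Why: Decarboxylative anti-elimination of the β-bromo carboxylate (the cinnamic acid dibromide → (Z)-β-bromostyrene type) is stereospecific and should give the (Z)-β-bromoacrylate with Br cis to the ester.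

Step 12
Reactants: 16 tert-butyl (Z)-2-(bromomethylidene)-5-(1,3-dioxolan-2-yl)pentanoate
Product: 17 tert-butyl (Z)-2-(bromomethylidene)-6-oxohexanoate
Conditions: AcOH/H2O/THF (3:1:1), 45 °C
Reagents that add atoms: water, O
Why: Mild acid hydrolysis of the dioxolane, which the tert-butyl ester and the vinyl bromide should survive.

Step 13
Reactants: 17 tert-butyl (Z)-2-(bromomethylidene)-6-oxohexanoate
Product: 18 tert-butyl (2Z,5S)-2-(bromomethylidene)-5-formyl-6-hydroxyhexanoate
Conditions: (R)-α,α-diphenylprolinol trimethylsilyl ether (20 mol%), aq. formaldehyde, pH 7 phosphate buffer, toluene, rt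
Reagents that add atoms: formaldehyde, C=O
Why: Enamine-catalysed α-hydroxymethylation of an aldehyde, in which the catalyst shields one enamine face and so sets the (S) centre that becomes the CH2-bearing cyclopentane carbon; intramolecular Michael closure onto the bromoacrylate would be 5-endo and is disfavoured.

Step 14
Reactants: 18 tert-butyl (2Z,5S)-2-(bromomethylidene)-5-formyl-6-hydroxyhexanoate
Product: 19 tert-butyl (2Z,5R,6E)-2-(bromomethylidene)-5-(hydroxymethyl)-7-methyl-8-oxooct-6-enoate
Conditions: Ph3P=C(CH3)CHO (1.2 equiv), CH2Cl2, rt → 40 °C, used on crude 18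
Reagents that add atoms: 2-(triphenylphosphoranylidene)propanal, CC(C=O)=P(c1ccccc1)(c1ccccc1)c1ccccc1
Why: Wittig olefination with the stabilised formyl ylide should give the (E)-trisubstituted enal under neutral conditions that do not epimerise the labile α-centre.

Step 15
Reactants: 19 tert-butyl (2Z,5R,6E)-2-(bromomethylidene)-5-(hydroxymethyl)-7-methyl-8-oxooct-6-enoate
Product: 20 tert-butyl (2Z,5R,6E)-2-(bromomethylidene)-5-(iodomethyl)-7-methyl-8-oxooct-6-enoate
Conditions: I2, PPh3, imidazole, CH2Cl2, 0 °C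
Reagents that add atoms: iodine, II
Why: Appel-type iodination of the primary alcohol; done before the diene is present.

Step 16
Reactants: 20 tert-butyl (2Z,5R,6E)-2-(bromomethylidene)-5-(iodomethyl)-7-methyl-8-oxooct-6-enoate
Product: 21 tert-butyl (2Z,5R,6E)-2-(bromomethylidene)-5-(iodomethyl)-7-methylnona-6,8-dienoate
Conditions: Ph3PCH3Br, NaHMDS, THF, −78 → 0 °C (1.1 equiv ylide)
Reagents that add atoms: methyltriphenylphosphonium bromide, C[P+](c1ccccc1)(c1ccccc1)c1ccccc1.[Br-]
Why: Wittig methylenation of the enal at low temperature gives the 2-methyl-1,3-diene; the β-branched primary iodide should react far more slowly with the ylide.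

Step 17
Reactants: 21 tert-butyl (2Z,5R,6E)-2-(bromomethylidene)-5-(iodomethyl)-7-methylnona-6,8-dienoate
Product: 22 tert-butyl 4-bromo-1-(iodomethyl)-7-methyl-1,2,3,4,5,7a-hexahydroindene-3a-carboxylate (trans ring fusion; Br cis to the ester; CH2I cis to H-7a)
Conditions: toluene (0.01 M), BHT (cat.), 120 °C, sealed tube
Reagents that add atoms: none
Why: Intramolecular Diels–Alder reaction with a three-atom tether: the ester on the tether-bearing dienophile carbon should lie endo and the tether anti, giving the trans-fused hydrindene; the (Z)-dienophile transfers Br cis to the angular ester, and A(1,3) strain between the diene methyl and the allylic centre directs the face so that CH2I ends cis to the ring-fusion hydrogen.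

Step 18
Reactants: 22 tert-butyl 4-bromo-1-(iodomethyl)-7-methyl-1,2,3,4,5,7a-hexahydroindene-3a-carboxylate
Product: 24 tricyclic bromo iodo γ-lactone, via carboxylic acid 23 (not isolated)
Conditions: TFA/CH2Cl2 (1:3), 0 °C → rt; then TfOH (10 mol%), 0 °C
Reagents that add atoms: none
Why: Acidolysis of the tert-butyl ester, then Markovnikov protonation of the trisubstituted alkene and capture of the tertiary cation by the angular carboxylic acid (cation–olefin lactonisation) should close the bridged γ-lactone; the new quaternary centre can only form with C–O on the face of the carboxyl bridge.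

Step 19
Reactants: 10 (S)-4-bromo-3,3-dimethylcyclohexan-1-one (1.5 equiv); 24 tricyclic bromo iodo γ-lactone
Product: 25 target CNP0282702.2
Conditions: SmI2 (2.5 equiv), NiI2 (2 mol%), THF, 0 °C
Reagents that add atoms: none
Why: Samarium Barbier reaction: the bulky alkylsamarium should add by equatorial attack, anti to the axial C3 methyl of the chair with equatorial bromine, placing OH axial and cis to Br; the hindered secondary bromides and the lactone should survive SmI2 without HMPA.

**Compound list**
1 | 4,4-dimethylcyclopent-2-en-1-one | CC1(C)CC(=O)C=C1 | starting material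
2 | (R)-4,4-dimethyl-3-(Bpin)cyclopentan-1-one | CC1(C)CC(=O)C[C@H]1B2OC(C)(C)C(C)(C)O2 | intermediate
3 | trimethyl{[(3R)-4,4-dimethyl-3-(Bpin)cyclopent-1-en-1-yl]oxy}silane | CC1(C)CC(O[Si](C)(C)C)=C[C@H]1B2OC(C)(C)C(C)(C)O2 | intermediate
4 | (4R)-3,3-dimethyl-4-(Bpin)-1-(trimethylsilyloxy)bicyclo[3.1.0]hexane, cyclopropane anti to Bpin | CC1(C)C[C@]2(O[Si](C)(C)C)C[C@@H]2[C@H]1B3OC(C)(C)C(C)(C)O3 | intermediate
5 | (4R)-3,3-dimethyl-4-(Bpin)bicyclo[3.1.0]hexan-1-ol | CC1(C)C[C@]2(O)C[C@@H]2[C@H]1B3OC(C)(C)C(C)(C)O3 | intermediate (not isolated)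
6 | (R)-3,3-dimethyl-4-(Bpin)cyclohexan-1-one | CC1(C)CC(=O)CC[C@H]1B2OC(C)(C)C(C)(C)O2 | intermediate
7 | (8R)-7,7-dimethyl-8-(Bpin)-1,4-dioxaspiro[4.5]decane | CC1(C)CC2(OCCO2)CC[C@H]1B3OC(C)(C)C(C)(C)O3 | intermediate
8 | lithium [3,5-bis(trifluoromethyl)phenyl](pinacolato)borate complex of 7 | [Li+].CC1(C)CC2(OCCO2)CC[C@H]1[B-]3(OC(C)(C)C(C)(C)O3)c4cc(cc(c4)C(F)(F)F)C(F)(F)F | intermediate (not isolated)
9 | (8S)-8-bromo-7,7-dimethyl-1,4-dioxaspiro[4.5]decane | CC1(C)CC2(OCCO2)CC[C@@H]1Br | intermediate
10 | (S)-4-bromo-3,3-dimethylcyclohexan-1-one | CC1(C)CC(=O)CC[C@@H]1Br | intermediate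
11 | tert-butyl 2-(diethoxyphosphoryl)acetate | CCOP(=O)(OCC)CC(=O)OC(C)(C)C | starting material
12 | 2-(3-bromopropyl)-1,3-dioxolane | BrCCCC1OCCO1 | starting material
13 | tert-butyl 2-(diethoxyphosphoryl)-5-(1,3-dioxolan-2-yl)pentanoate (racemic) | CCOP(=O)(OCC)C(CCCC1OCCO1)C(=O)OC(C)(C)C | intermediate
14 | (E)-3-(tert-butoxycarbonyl)-6-(1,3-dioxolan-2-yl)hex-2-enoic acid | OC(=O)/C=C(\CCCC1OCCO1)C(=O)OC(C)(C)C | intermediate
15 | (2S*,3R*)-2,3-dibromo-3-(tert-butoxycarbonyl)-6-(1,3-dioxolan-2-yl)hexanoic acid (racemic, one enantiomer drawn) | OC(=O)[C@H](Br)[C@](Br)(C(=O)OC(C)(C)C)CCCC1OCCO1 | intermediate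
16 | tert-butyl (Z)-2-(bromomethylidene)-5-(1,3-dioxolan-2-yl)pentanoate | Br/C=C(/CCCC1OCCO1)C(=O)OC(C)(C)C | intermediate
17 | tert-butyl (Z)-2-(bromomethylidene)-6-oxohexanoate | Br/C=C(/CCCC=O)C(=O)OC(C)(C)C | intermediate
18 | tert-butyl (2Z,5S)-2-(bromomethylidene)-5-formyl-6-hydroxyhexanoate | OC[C@@H](C=O)CC/C(C(=O)OC(C)(C)C)=C/Br | intermediate
19 | tert-butyl (2Z,5R,6E)-2-(bromomethylidene)-5-(hydroxymethyl)-7-methyl-8-oxooct-6-enoate | OC[C@@H](/C=C(C)/C=O)CC/C(C(=O)OC(C)(C)C)=C/Br | intermediate
20 | tert-butyl (2Z,5R,6E)-2-(bromomethylidene)-5-(iodomethyl)-7-methyl-8-oxooct-6-enoate | IC[C@@H](/C=C(C)/C=O)CC/C(C(=O)OC(C)(C)C)=C/Br | intermediate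
21 | tert-butyl (2Z,5R,6E)-2-(bromomethylidene)-5-(iodomethyl)-7-methylnona-6,8-dienoate | IC[C@@H](/C=C(C)/C=C)CC/C(C(=O)OC(C)(C)C)=C/Br | intermediate
22 | tert-butyl 4-bromo-1-(iodomethyl)-7-methyl-1,2,3,4,5,7a-hexahydroindene-3a-carboxylate (trans-fused; Br cis to ester; CH2I cis to H-7a) | IC[C@@H]1CC[C@]2(C(=O)OC(C)(C)C)[C@@H](Br)CC=C(C)[C@@H]12 | intermediate
23 | 4-bromo-1-(iodomethyl)-7-methyl-1,2,3,4,5,7a-hexahydroindene-3a-carboxylic acid (same configuration as 22) | IC[C@@H]1CC[C@]2(C(=O)O)[C@@H](Br)CC=C(C)[C@@H]12 | intermediate (not isolated)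
24 | tricyclic bromo iodo γ-lactone: trans-hydrindane whose angular carboxyl is lactonised onto the methyl-bearing tertiary carbon, equatorial Br next to the angular carbon, CH2I on the cyclopentane | IC[C@@H]2CC[C@]34C(=O)O[C@](C)(CC[C@@H]3Br)[C@@H]24 | intermediate
25 | target CNP0282702.2: (1S,4S)-4-bromo-3,3-dimethylcyclohexan-1-ol carrying at C1 the CH2 link to the tricyclic bromo lactone | CC1(C)C[C@@](O)(C[C@@H]2CC[C@]34C(=O)O[C@](C)(CC[C@@H]3Br)[C@@H]24)CC[C@@H]1Br | target

**Totals and risks**
Total step count: 19. Longest linear sequence: 12 steps (steps 8–19); the ring-A branch (steps 1–7) joins in step 19.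

Steps most likely to fail:

1. Step 19 (Barbier coupling). The C4 bromide biases the ring flip of ketone 10 only weakly. Each chair has an axial C3 methyl and leads, by equatorial attack, to a different C1 epimer, so facial discrimination may be poor. Reduction of a C–Br bond or attack on the lactone may also compete.

2. Step 17 (intramolecular Diels–Alder). The tether-endo transition state would give the cis-fused hydrindene, and the triene may polymerise or isomerise at 120 °C. Fallback, setting out from 21 and coming back at 23 and so at 24: DIBAL-H reduction of the ester gives the allylic alcohol (2Z,5R,6E)-2-(bromomethylidene)-5-(iodomethyl)-7-methylnona-6,8-dien-1-ol F1. MnO2 oxidation gives the enal (2Z,5R,6E)-2-(bromomethylidene)-5-(iodomethyl)-7-methylnona-6,8-dienal F2. A Me2AlCl-promoted cycloaddition at −78 °C, in which the complexed aldehyde holds the carbonyl-endo, tether-anti geometry, gives the angular aldehyde 4-bromo-1-(iodomethyl)-7-methyl-1,2,3,4,5,7a-hexahydroindene-3a-carbaldehyde F3. Pinnick oxidation then gives acid 23, which lactonises as in step 18.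

3. Step 13 (organocatalytic hydroxymethylation). The amine catalyst may be consumed by addition–elimination on the β-bromoacrylate, and the β-hydroxy aldehyde may dehydrate or epimerise. Fallback, setting out from 17 and coming back at 19, using an Evans auxiliary:
 - Pinnick oxidation gives (Z)-5-(bromomethylidene)-6-(tert-butoxy)-6-oxohexanoic acid F4.
 - Mixed-anhydride acylation of lithiated (R)-4-benzyl-2-oxazolidinone gives the imide tert-butyl (Z)-6-[(4R)-4-benzyl-2-oxo-oxazolidin-3-yl]-2-(bromomethylidene)-6-oxohexanoate F5.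
 - Titanium-enolate hydroxymethylation (TiCl4, iPr2NEt, s-trioxane) gives the α-hydroxymethyl imide F6.
 - TBSCl/imidazole gives the silyl ether F7.
 - LiBH4 removes the auxiliary to give the mono-silylated diol tert-butyl (2Z,5R)-2-(bromomethylidene)-5-[(tert-butyldimethylsilyloxy)methyl]-6-hydroxyhexanoate F8.
 - Dess–Martin oxidation gives the O-TBS aldehyde F9.
 - The Wittig reaction of step 14 gives the O-TBS enal F10, and HF·pyridine gives 19.

**Further compounds**
F1 | step 17 | (2Z,5R,6E)-2-(bromomethylidene)-5-(iodomethyl)-7-methylnona-6,8-dien-1-ol | IC[C@@H](/C=C(C)/C=C)CC/C(CO)=C/Br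
F2 | step 17 | (2Z,5R,6E)-2-(bromomethylidene)-5-(iodomethyl)-7-methylnona-6,8-dienal | IC[C@@H](/C=C(C)/C=C)CC/C(C=O)=C/Br
F3 | step 17 | 4-bromo-1-(iodomethyl)-7-methyl-1,2,3,4,5,7a-hexahydroindene-3a-carbaldehyde (configuration as 22) | IC[C@@H]1CC[C@]2(C=O)[C@@H](Br)CC=C(C)[C@@H]12
F4 | step 13 | (Z)-5-(bromomethylidene)-6-(tert-butoxy)-6-oxohexanoic acid | OC(=O)CCC/C(C(=O)OC(C)(C)C)=C/Br
F5 | step 13 | tert-butyl (Z)-6-[(4R)-4-benzyl-2-oxo-oxazolidin-3-yl]-2-(bromomethylidene)-6-oxohexanoate | O=C(CCC/C(C(=O)OC(C)(C)C)=C/Br)N1[C@H](Cc2ccccc2)COC1=O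
F6 | step 13 | α-hydroxymethyl imide | OC[C@@H](C(=O)N1[C@H](Cc2ccccc2)COC1=O)CC/C(C(=O)OC(C)(C)C)=C/Br
F7 | step 13 | O-TBS α-hydroxymethyl imide | CC(C)(C)[Si](C)(C)OC[C@@H](C(=O)N1[C@H](Cc2ccccc2)COC1=O)CC/C(C(=O)OC(C)(C)C)=C/Br
F8 | step 13 | tert-butyl (2Z,5R)-2-(bromomethylidene)-5-[(tert-butyldimethylsilyloxy)methyl]-6-hydroxyhexanoate | CC(C)(C)[Si](C)(C)OC[C@@H](CO)CC/C(C(=O)OC(C)(C)C)=C/Br
F9 | step 13 | O-TBS aldehyde (silyl ether of 18) | CC(C)(C)[Si](C)(C)OC[C@@H](C=O)CC/C(C(=O)OC(C)(C)C)=C/Br
F10 | step 13 | O-TBS enal (silyl ether of 19) | CC(C)(C)[Si](C)(C)OC[C@@H](/C=C(C)/C=O)CC/C(C(=O)OC(C)(C)C)=C/Br
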